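**Retrosynthetic overview**
1. Key disconnection, a C–O bond: the ring ketone oxygen is installed last, by oxidative 1,3-transposition of a tertiary cyclohexa-2,4-dienyl carbinol; the same oxidation turns the side-chain carbinol into the ethyl ketone.
2. Ring–side-chain C–C bond: 1,2-addition of an (E)-alkenylcerium reagent to a 6,6-disubstituted cyclohexa-2,4-dienone; the side-chain methyl stereocentre comes from a Marshall propargylation.
3. Quaternary stereocentre: enantioselective ortho-dearomatisation of a trimethylphenol by ligand coupling on lead with a pyranonyl group (the proposed new step).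
4. Pyranonyl donor: ring C–H metalation and stannylation of an α-methoxy-γ-pyranone made from a β-keto ester by formylation, lactonisation and O-methylation.
5. Ring order: pyranone ring first (lactonisation), carbocyclic dienone second (dearomatisation of the phenol ring); no ring is closed afterwards.

Assumption 1: oxygen-bound salts (enolates, alkoxides) of a numbered compound are counted as that compound; species with a carbon–metal bond are numbered as intermediates.
Assumption 2: the sense of induction in step 4 cannot be predicted; both antipodes of the ligand are commercial, and the first run settles the choice (checked on 9 by X-ray or ECD).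

**Route**

Step 1
Reactants: 1 methyl 2-methyl-3-oxopentanoate
Product: 3 4-hydroxy-3,5-dimethyl-2H-pyran-2-one, via methyl 2,4-dimethyl-3,5-dioxopentanoate 2 (not isolated)
Conditions: NaH, THF, 0 °C; n-BuLi, 0 °C; HCO2Me, −78 to 0 °C; aq. HCl; crude 2, DBU, PhMe, 80 °C
Reagents that add atoms: methyl formate, COC=O
Why: The Huckin–Weiler dianion of the β-keto ester is formylated at its terminal carbon (crossed Claisen condensation) and the formyl enol lactonises onto the ester under DBU (4-hydroxy-2-pyranone synthesis); no stereocentre survives.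

Step 2
Reactants: 3 4-hydroxy-3,5-dimethyl-2H-pyran-2-one
Product: 4 2-methoxy-3,5-dimethyl-4H-pyran-4-one
Conditions: MeOTf, CH2Cl2, 0 °C to rt
Reagents that add atoms: methyl trifluoromethanesulfonate, COS(=O)(=O)C(F)(F)F
Why: Hard O-methylation of a 3,5-dimethyl-4-hydroxy-2-pyranone takes place at the lactone carbonyl oxygen and gives the α-methoxy-γ-pyranone after loss of the proton (regioselective O-alkylation).

Step 3
Reactants: 4 2-methoxy-3,5-dimethyl-4H-pyran-4-one
Product: 6 2-methoxy-3,5-dimethyl-6-(tributylstannyl)-4H-pyran-4-one, via pyranonylmagnesium chloride 5 (not isolated)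
Conditions: (2,2,6,6-tetramethylpiperidin-1-yl)MgCl·LiCl, THF, −40 °C; Bu3SnCl, −40 °C to rt
Reagents that add atoms: tributyltin chloride, CCCC[Sn](Cl)(CCCC)CCCC
Why: Directed metalation removes the only ring C–H, which lies next to the ring oxygen, and the pyranonyl-magnesium species is trapped by Bu3SnCl (metalation then stannylation).

Step 4
Reactants: 6 2-methoxy-3,5-dimethyl-6-(tributylstannyl)-4H-pyran-4-one, 7 2,4,6-trimethylphenol
Product: 9 2-methoxy-3,5-dimethyl-6-[(1R)-1,3,5-trimethyl-6-oxocyclohexa-2,4-dien-1-yl]-4H-pyran-4-one, via pyranonyllead triacetate 8 (not isolated)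
Conditions: Pb(OAc)4 (1.0 equiv), Hg(OAc)2 (5 mol %), CHCl3, 40 °C; then 7, 2,2′-isopropylidenebis(4-phenyl-2-oxazoline) (1.5 equiv, the antipode that gives (R)-9), 4 Å MS, PhMe–CHCl3, −30 °C
Reagents that add atoms: none
Why: Proposed new method: tin-to-lead exchange gives the pyranonyl-lead triacetate, the phenol displaces one acetate to give an aryloxy–lead species held in the pocket of the lead-bound chiral bis(oxazoline), and ligand coupling (tetravalent lead going to divalent lead through a cyclic transition state) moves the pyranonyl group from lead to one of the two enantiotopic faces of a methyl-bearing ortho carbon, so the ligand antipode decides the configuration of the new quaternary centre, while delivery from the oxygen-bound metal is expected to disfavour O- and para-attack; the closest known reaction type is the pyridine-promoted Pinhey ortho-arylation of 2,4,6-trimethylphenol with aryllead triacetates (racemic 6-aryl-2,4,6-trimethylcyclohexa-2,4-dienones) together with chiral-amine-controlled aryllead couplings to axially chiral biaryls, and what is new is the 4-pyranon-2-yl group as migrating ligand and the control of a central quaternary stereocentre.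

Step 5
Reactants: 10 (R)-but-3-yn-2-ol
Product: 11 (R)-but-3-yn-2-yl methanesulfonate
Conditions: MsCl, Et3N, CH2Cl2, −78 to 0 °C
Reagents that add atoms: methanesulfonyl chloride, CS(=O)(=O)Cl
Why: Mesylation takes place at oxygen and leaves the (R) stereocentre untouched.

Step 6
Reactants: 11 (R)-but-3-yn-2-yl methanesulfonate, 12 propanal
Product: 14 (3R,4S)-4-methylhex-5-yn-3-ol, via allenyl(ethyl)zinc 13 (not isolated)
Conditions: Pd(OAc)2 (5 mol %), PPh3 (5 mol %), Et2Zn (3 equiv), THF, −78 to −20 °C; aq. NH4Cl
Reagents that add atoms: none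
Why: Marshall propargylation: zerovalent palladium opens the mesylate by anti SN2′ attack, transmetalation gives the axially chiral allenylzinc, and its syn SE2′ addition to propanal through a cyclic transition state transfers the chirality to the (S) methyl-bearing carbon (the anti carbinol predominates and this carbinol centre is erased in step 10).

Step 7
Reactants: 14 (3R,4S)-4-methylhex-5-yn-3-ol
Product: 16 (3R,4S)-4-methylhept-5-yn-3-ol, via dilithio acetylide alkoxide 15 (not isolated)
Conditions: n-BuLi (2.1 equiv), THF, −78 to −20 °C; MeI (1.05 equiv), −78 °C to rt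
Reagents that add atoms: iodomethane, CI
Why: In the dianion the lithium acetylide is far more nucleophilic towards iodomethane than the lithium alkoxide (C-methylation of a terminal alkyne), and both stereocentres are untouched.

Step 8
Reactants: 16 (3R,4S)-4-methylhept-5-yn-3-ol
Product: 18 (3R,4S,5E)-6-iodo-4-methylhept-5-en-3-ol, via doubly zirconated alkenyl alkoxide 17 (not isolated)
Conditions: Cp2Zr(H)Cl (3 equiv), THF, 50 °C; then I2, 0 °C
Reagents that add atoms: iodine, II
Why: Hydrozirconation is a syn addition that, with excess Cp2Zr(H)Cl under equilibration, places zirconium on the less hindered methyl-bearing alkyne carbon, and iodinolysis of the C–Zr bond with retention fixes the (E)-alkenyl iodide (hydrozirconation–iodination).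

Step 9
Reactants: 18 (3R,4S,5E)-6-iodo-4-methylhept-5-en-3-ol, 9 2-methoxy-3,5-dimethyl-6-[(1R)-1,3,5-trimethyl-6-oxocyclohexa-2,4-dien-1-yl]-4H-pyran-4-one
Product: 21 6-[(1S)-2-hydroxy-2-[(2E,4S,5R)-5-hydroxy-4-methylhept-2-en-2-yl]-1,3,5-trimethylcyclohexa-3,5-dien-1-yl]-2-methoxy-3,5-dimethyl-4H-pyran-4-one (both epimers at the new ring carbinol), via dilithio alkenyl alkoxide 19 (not isolated), via alkenylcerium dichloride 20 (not isolated)
Conditions: 18 (1.5 equiv), t-BuLi (3.1 equiv per 18), Et2O, −78 °C; CeCl3, THF, −78 °C; then 9, −78 to −40 °C; aq. NH4Cl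
Reagents that add atoms: none
Why: Iodine–lithium exchange keeps the alkene geometry and the weakly basic organocerium adds 1,2 to the hindered, non-enolisable dienone carbonyl in preference to the vinylogous ester of the pyranone (Imamoto organocerium addition); the new carbinol centre is uncontrolled and is removed in step 10.

Step 10
Reactants: 21 6-[(1S)-2-hydroxy-2-[(2E,4S,5R)-5-hydroxy-4-methylhept-2-en-2-yl]-1,3,5-trimethylcyclohexa-3,5-dien-1-yl]-2-methoxy-3,5-dimethyl-4H-pyran-4-one
Product: 22 2-methoxy-3,5-dimethyl-6-[(1S)-1,3,5-trimethyl-2-[(2E,4S)-4-methyl-5-oxohept-2-en-2-yl]-4-oxocyclohexa-2,5-dien-1-yl]-4H-pyran-4-one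
Conditions: pyridinium chlorochromate [C5H5NH][CrO3Cl] (5 equiv), 4 Å MS, CH2Cl2, 0 °C to rt
Reagents that add atoms: pyridinium chlorochromate, [O-][Cr](=O)(=O)Cl.c1cc[nH+]cc1
Why: Babler–Dauben oxidative transposition: the tertiary chromate ester shifts [3,3] across the ring allyl unit, which forms the new C–O bond at the ring CH para to the quaternary carbon, and the doubly allylic secondary chromate is oxidised to the cross-conjugated dienone, while the same reagent oxidises the side-chain carbinol to the ethyl ketone without touching the adjacent (S) centre; a shift into the side chain would need a crowded exocyclic tetrasubstituted alkene and the other ring CH is shielded by the quaternary carbon.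

**Compound list**
1 | methyl 2-methyl-3-oxopentanoate (racemic) | CCC(=O)C(C)C(=O)OC | starting material
2 | methyl 2,4-dimethyl-3,5-dioxopentanoate (stereoisomer and enol mixture) | COC(=O)C(C)C(=O)C(C)C=O | intermediate
3 | 4-hydroxy-3,5-dimethyl-2H-pyran-2-one | CC1=COC(=O)C(C)=C1O | intermediate
4 | 2-methoxy-3,5-dimethyl-4H-pyran-4-one | COc1occ(C)c(=O)c1C | intermediate
5 | chlorido(6-methoxy-3,5-dimethyl-4-oxo-4H-pyran-2-yl)magnesium (LiCl complex) | COc1oc([Mg]Cl)c(C)c(=O)c1C | intermediate
6 | 2-methoxy-3,5-dimethyl-6-(tributylstannyl)-4H-pyran-4-one | CCCC[Sn](CCCC)(CCCC)c1oc(OC)c(C)c(=O)c1C | intermediate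
7 | 2,4,6-trimethylphenol | Cc1cc(C)c(O)c(C)c1 | starting material
8 | (6-methoxy-3,5-dimethyl-4-oxo-4H-pyran-2-yl)lead triacetate | CC(=O)O[Pb](OC(C)=O)(OC(C)=O)c1oc(OC)c(C)c(=O)c1C | intermediate
9 | 2-methoxy-3,5-dimethyl-6-[(1R)-1,3,5-trimethyl-6-oxocyclohexa-2,4-dien-1-yl]-4H-pyran-4-one | O=C1C(C)=CC(C)=C[C@]1(C)c1oc(OC)c(C)c(=O)c1C | intermediate
10 | (R)-but-3-yn-2-ol | C[C@@H](O)C#C | starting material
11 | (R)-but-3-yn-2-yl methanesulfonate | C[C@@H](OS(C)(=O)=O)C#C | intermediate
12 | propanal | CCC=O | starting material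
13 | (Sa)-buta-1,2-dien-1-yl(ethyl)zinc | [H]C([Zn]CC)=[C@]=C([H])C | intermediate
14 | (3R,4S)-4-methylhex-5-yn-3-ol | CC[C@@H](O)[C@@H](C)C#C | intermediate
15 | lithium (3R,4S)-6-lithio-4-methylhex-5-yn-3-olate | CC[C@@H](O[Li])[C@@H](C)C#C[Li] | intermediate
16 | (3R,4S)-4-methylhept-5-yn-3-ol | CC[C@@H](O)[C@@H](C)C#CC | intermediate
17 | (3R,4S,5E)-4-methylhept-5-en-3-ol carrying Zr(Cp)2Cl on O and on C6 (cyclopentadienyl rings drawn σ-bonded) | CC[C@@H](O[Zr](Cl)(C1C=CC=C1)C1C=CC=C1)[C@@H](C)/C=C(\C)[Zr](Cl)(C1C=CC=C1)C1C=CC=C1 | intermediate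
18 | (3R,4S,5E)-6-iodo-4-methylhept-5-en-3-ol | CC[C@@H](O)[C@@H](C)/C=C(\C)I | intermediate
19 | lithium (3R,4S)-6-lithio-4-methylhept-5-en-3-olate, lithium trans to C4 (geometry of 18 kept) | CC[C@@H](O[Li])[C@@H](C)/C=C(\C)[Li] | intermediate
20 | lithium (3R,4S,5E)-6-(dichlorocerio)-4-methylhept-5-en-3-olate | CC[C@@H](O[Li])[C@@H](C)/C=C(\C)[Ce](Cl)Cl | intermediate
21 | 6-[(1S)-2-hydroxy-2-[(2E,4S,5R)-5-hydroxy-4-methylhept-2-en-2-yl]-1,3,5-trimethylcyclohexa-3,5-dien-1-yl]-2-methoxy-3,5-dimethyl-4H-pyran-4-one (epimer mixture at ring C2) | CC[C@@H](O)[C@@H](C)/C=C(\C)C1(O)C(C)=CC(C)=C[C@]1(C)c1oc(OC)c(C)c(=O)c1C | intermediate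
22 | 2-methoxy-3,5-dimethyl-6-[(1S)-1,3,5-trimethyl-2-[(2E,4S)-4-methyl-5-oxohept-2-en-2-yl]-4-oxocyclohexa-2,5-dien-1-yl]-4H-pyran-4-one | CCC(=O)[C@@H](C)/C=C(\C)C1=C(C)C(=O)C(C)=C[C@]1(C)c1oc(OC)c(C)c(=O)c1C | target

**Step count**
Total: 10 steps. Longest linear sequence: 6 steps (steps 1, 2, 3, 4, 9, 10; the side-chain arm, steps 5, 6, 7, 8, 9, 10, is equally long).

**Three steps most likely to fail**

Step 4, the proposed new ligand coupling. The pyranonyl group may transfer sluggishly from lead, and the chiral ligand may give low enantioselectivity. Fallback with known chemistry, setting out from 6 and 7: run the coupling under the classical aryllead triacetate conditions with pyridine as the lead ligand to obtain the racemic dienone F1, then resolve it by preparative chiral-phase SFC, keeping 9 and setting aside the (S)-enantiomer F2. The fallback re-joins the route at 9.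

Step 9, addition to the hindered dienone. The dianionic reagent may be poorly soluble or too unreactive towards a carbonyl flanked by a quaternary carbon, or it may attack the methoxy-bearing carbon of the pyranone. Fallback, setting out from 18: protect the carbinol (Et3SiCl, imidazole) as the triethylsilyl ether F3, convert it by iodine–lithium exchange (t-BuLi, 2 equiv) into the soluble mono-lithium reagent F4, add this to 9 at −78 °C to give the silyl-protected carbinol F5, and cleave the silyl ether with HF·pyridine. The fallback re-joins the route at 21.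

Step 10, the oxidative transposition. The chromate may shift towards the side chain, and the acidic reagent may ionise the dienyl carbinol or erode the α-stereocentre of the new β,γ-unsaturated ketone. Fallback, setting out from 21: separate the transposition from the oxidation by isomerising the tertiary carbinol with catalytic Ph3SiOReO3 (non-oxidative [3,3] shift through a perrhenate ester, under thermodynamic control) to the ring-transposed diol F6, then oxidise both secondary carbinols with Dess–Martin periodinane buffered with NaHCO3. The fallback re-joins the route at 22.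

**Further compounds**
F1 | step 4 | racemic 2-methoxy-3,5-dimethyl-6-(1,3,5-trimethyl-6-oxocyclohexa-2,4-dien-1-yl)-4H-pyran-4-one | O=C1C(C)=CC(C)=CC1(C)c1oc(OC)c(C)c(=O)c1C
F2 | step 4 | 2-methoxy-3,5-dimethyl-6-[(1S)-1,3,5-trimethyl-6-oxocyclohexa-2,4-dien-1-yl]-4H-pyran-4-one | O=C1C(C)=CC(C)=C[C@@]1(C)c1oc(OC)c(C)c(=O)c1C
F3 | step 9 | triethyl{[(3R,4S,5E)-6-iodo-4-methylhept-5-en-3-yl]oxy}silane | CC[C@@H](O[Si](CC)(CC)CC)[C@@H](C)/C=C(\C)I
F4 | step 9 | [(4S,5R)-4-methyl-5-(triethylsilyloxy)hept-2-en-2-yl]lithium, lithium trans to C4 | CC[C@@H](O[Si](CC)(CC)CC)[C@@H](C)/C=C(\C)[Li]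
F5 | step 9 | 6-[(1S)-2-hydroxy-1,3,5-trimethyl-2-[(2E,4S,5R)-4-methyl-5-(triethylsilyloxy)hept-2-en-2-yl]cyclohexa-3,5-dien-1-yl]-2-methoxy-3,5-dimethyl-4H-pyran-4-one (epimer mixture at ring C2) | CC[C@@H](O[Si](CC)(CC)CC)[C@@H](C)/C=C(\C)C1(O)C(C)=CC(C)=C[C@]1(C)c1oc(OC)c(C)c(=O)c1C
F6 | step 10 | 6-[(1S)-4-hydroxy-2-[(2E,4S,5R)-5-hydroxy-4-methylhept-2-en-2-yl]-1,3,5-trimethylcyclohexa-2,5-dien-1-yl]-2-methoxy-3,5-dimethyl-4H-pyran-4-one (epimer mixture at ring C4) | CC[C@@H](O)[C@@H](C)/C=C(\C)C1=C(C)C(O)C(C)=C[C@]1(C)c1oc(OC)c(C)c(=O)c1C
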